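**Retrosynthetic overview**
1. Target 13 comes from its tris-MOM ether 12 by mild acidic acetal cleavage. MOM is used because the vinyl group rules out hydrogenolysis and strong Lewis acids.
2. Ring C (the pyranone) is formed last, by Algar–Flynn–Oyamada oxidative cyclisation of 2'-hydroxychalcone 10.
3. Chalcone 10 comes from an intermolecular Claisen–Schmidt aldol condensation of acetophenone 6 (ring A) with aldehyde 8 (ring B); this makes the key C–C bond.
4. Acetophenone 6 comes from site-selective bis-MOM protection of 5, which comes from an aromatic Claisen rearrangement of the symmetric 4-O-prenyl ether 3 (from phloroacetophenone 1 and prenyl bromide 2).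
5. Rings A and B are bought preformed; only ring C is built.

Assumption: the target has no stereocentre (it is achiral), so no enantiocontrol is needed; the only stereo-element on the route is the E double bond of chalcone 10, and intermediates 4, 9 and 11 are racemic and transient.

**Route**

Step 1
Reactants: 1 1-(2,4,6-trihydroxyphenyl)ethanone (phloroacetophenone, dried); 2 1-bromo-3-methylbut-2-ene (prenyl bromide)
Product: 3 1-[2,6-dihydroxy-4-(3-methylbut-2-enyloxy)phenyl]ethanone
Conditions: 2 (1.0 equiv), K2CO3 (1.1 equiv), acetone, reflux, 6 h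
Reagents that add atoms: none
Why: Williamson ether synthesis; the 4-OH is para to the acetyl group and not hydrogen-bonded, so it is the most acidic and nucleophilic hydroxyl and is alkylated while the two chelated ortho-OH groups stay free.

Step 2
Reactants: 3 1-[2,6-dihydroxy-4-(3-methylbut-2-enyloxy)phenyl]ethanone
Product: 5 1-[2,4,6-trihydroxy-3-(2-methylbut-3-en-2-yl)phenyl]ethanone, via ortho-dienone 4 (not isolated)
Conditions: N,N-diethylaniline, 185–190 °C, argon, 2–3 h; cold 1 M HCl wash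
Reagents that add atoms: none
Why: Aromatic Claisen rearrangement ([3,3]-sigmatropic shift with allyl inversion); the two ortho positions of 3 are equivalent by symmetry and the para position carries the acetyl group, so only the 3-(1,1-dimethylallyl) product can form after enolisation of dienone 4 (its single stereocentre is lost on aromatisation).

Step 3
Reactants: 5 1-[2,4,6-trihydroxy-3-(2-methylbut-3-en-2-yl)phenyl]ethanone
Product: 6 1-[2-hydroxy-4,6-bis(methoxymethoxy)-3-(2-methylbut-3-en-2-yl)phenyl]ethanone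
Conditions: MOMCl (2.2 equiv), i-Pr2NEt (3 equiv), CH2Cl2, 0 °C to rt
Reagents that add atoms: chloromethyl methyl ether (MOMCl), COCCl
Why: Regioselective phenol O-alkylation (MOM acetal formation); the free 4-OH and the unhindered chelated 6-OH react, while the 2-OH, chelated to the acetyl group and flanked by the quaternary carbon, stays free as the phenol needed for ring closure.

Step 4
Reactants: 7 4-hydroxybenzaldehyde
Product: 8 4-(methoxymethoxy)benzaldehyde
Conditions: MOMCl (1.2 equiv), i-Pr2NEt (1.5 equiv), CH2Cl2, 0 °C to rt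
Reagents that add atoms: chloromethyl methyl ether (MOMCl), COCCl
Why: Phenol O-alkylation to the MOM ether, which keeps the aldehyde electrophilic under the basic aldol conditions where a phenoxide would deactivate it.

Step 5
Reactants: 6 1-[2-hydroxy-4,6-bis(methoxymethoxy)-3-(2-methylbut-3-en-2-yl)phenyl]ethanone; 8 4-(methoxymethoxy)benzaldehyde
Product: 10 (E)-1-[2-hydroxy-4,6-bis(methoxymethoxy)-3-(2-methylbut-3-en-2-yl)phenyl]-3-[4-(methoxymethoxy)phenyl]prop-2-en-1-one, via aldol adduct 9 (not isolated)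
Conditions: KOH (50% aq, 10 equiv), EtOH, 0 °C to rt, 36–48 h; then cold dilute HCl to pH 5
Reagents that add atoms: none
Why: Claisen–Schmidt crossed aldol condensation; the enolate of methyl ketone 6 adds to the non-enolisable aldehyde 8, and E1cB dehydration of racemic aldol 9 gives the thermodynamically favoured E-enone, with the MOM ethers and the vinyl group inert to KOH.

Step 6
Reactants: 10 (E)-1-[2-hydroxy-4,6-bis(methoxymethoxy)-3-(2-methylbut-3-en-2-yl)phenyl]-3-[4-(methoxymethoxy)phenyl]prop-2-en-1-one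
Product: 12 3-hydroxy-5,7-bis(methoxymethoxy)-2-[4-(methoxymethoxy)phenyl]-8-(2-methylbut-3-en-2-yl)-4H-chromen-4-one, via dihydroflavonol 11 (not isolated)
Conditions: 30% H2O2 (6 equiv), NaOH (2 M aq), MeOH, 0 °C to rt, 16 h; then cold dilute HCl to pH 5
Reagents that add atoms: hydrogen peroxide, OO
Why: Algar–Flynn–Oyamada reaction; the 2'-phenoxide closes ring C by oxa-Michael addition with oxygenation at C3 to the racemic trans-dihydroflavonol 11, which further H2O2 dehydrogenates to the achiral flavonol, while the unactivated vinyl group is inert to nucleophilic peroxide.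

Step 7
Reactants: 12 3-hydroxy-5,7-bis(methoxymethoxy)-2-[4-(methoxymethoxy)phenyl]-8-(2-methylbut-3-en-2-yl)-4H-chromen-4-one
Product: 13 3,5,7-trihydroxy-2-(4-hydroxyphenyl)-8-(2-methylbut-3-en-2-yl)-4H-chromen-4-one
Conditions: HCl (3 M aq), MeOH, 50 °C, 2–3 h, N2
Reagents that add atoms: none
Why: Acid-catalysed acetal methanolysis removes all three MOM groups, and the monosubstituted vinyl group survives because its protonation would give an unfavourable secondary cation under these mild conditions.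

**Compound list**
1 | 1-(2,4,6-trihydroxyphenyl)ethanone (phloroacetophenone) | CC(=O)c1c(O)cc(O)cc1O | starting material
2 | 1-bromo-3-methylbut-2-ene (prenyl bromide) | CC(C)=CCBr | starting material
3 | 1-[2,6-dihydroxy-4-(3-methylbut-2-enyloxy)phenyl]ethanone | CC(=O)c1c(O)cc(OCC=C(C)C)cc1O | intermediate
4 | 4-acetyl-3,5-dihydroxy-6-(2-methylbut-3-en-2-yl)cyclohexa-2,4-dien-1-one (racemic, not isolated) | CC(=O)C1=C(O)C(C(C)(C)C=C)C(=O)C=C1O | intermediate
5 | 1-[2,4,6-trihydroxy-3-(2-methylbut-3-en-2-yl)phenyl]ethanone | CC(=O)c1c(O)cc(O)c(C(C)(C)C=C)c1O | intermediate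
6 | 1-[2-hydroxy-4,6-bis(methoxymethoxy)-3-(2-methylbut-3-en-2-yl)phenyl]ethanone | CC(=O)c1c(OCOC)cc(OCOC)c(C(C)(C)C=C)c1O | intermediate
7 | 4-hydroxybenzaldehyde | O=Cc1ccc(O)cc1 | starting material
8 | 4-(methoxymethoxy)benzaldehyde | COCOc1ccc(C=O)cc1 | intermediate
9 | 3-hydroxy-1-[2-hydroxy-4,6-bis(methoxymethoxy)-3-(2-methylbut-3-en-2-yl)phenyl]-3-[4-(methoxymethoxy)phenyl]propan-1-one (racemic, not isolated) | COCOc1ccc(C(O)CC(=O)c2c(OCOC)cc(OCOC)c(C(C)(C)C=C)c2O)cc1 | intermediate
10 | (E)-1-[2-hydroxy-4,6-bis(methoxymethoxy)-3-(2-methylbut-3-en-2-yl)phenyl]-3-[4-(methoxymethoxy)phenyl]prop-2-en-1-one | COCOc1ccc(/C=C/C(=O)c2c(OCOC)cc(OCOC)c(C(C)(C)C=C)c2O)cc1 | intermediate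
11 | trans-3-hydroxy-5,7-bis(methoxymethoxy)-2-[4-(methoxymethoxy)phenyl]-8-(2-methylbut-3-en-2-yl)chroman-4-one (racemic, 2R,3R enantiomer drawn, not isolated) | O=C1[C@H](O)[C@@H](c2ccc(OCOC)cc2)Oc2c1c(OCOC)cc(OCOC)c2C(C)(C)C=C | intermediate
12 | 3-hydroxy-5,7-bis(methoxymethoxy)-2-[4-(methoxymethoxy)phenyl]-8-(2-methylbut-3-en-2-yl)-4H-chromen-4-one | C=CC(C)(C)c1c(OCOC)cc(OCOC)c2c(=O)c(O)c(-c3ccc(OCOC)cc3)oc12 | intermediate
13 | 3,5,7-trihydroxy-2-(4-hydroxyphenyl)-8-(2-methylbut-3-en-2-yl)-4H-chromen-4-one | C=CC(C)(C)c1c(O)cc(O)c2c(=O)c(O)c(-c3ccc(O)cc3)oc12 | target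

**Totals**
Total step count: 7. Longest linear sequence: 6 steps (steps 1, 2, 3, 5, 6, 7); the aldehyde branch is 1 step before the convergence.

**Three steps most likely to fail, with fallbacks**

Step 2 (Claisen rearrangement). At 190 °C the free phenol next to the new 1,1-dimethylallyl group can undergo the abnormal Claisen rearrangement or cyclise onto the vinyl group. The fallback sets out from 3 and comes back at 5, and it masks every phenol as it forms.
- Compound 3 is silylated in the flask with N,O-bis(trimethylsilyl)acetamide (5 equiv, N,N-diethylaniline, 60 °C) to 1-[4-(3-methylbut-2-enyloxy)-2,6-bis(trimethylsilyloxy)phenyl]ethanone F1.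
- The same solution is heated to 180 °C, where the [3,3] shift gives 4-acetyl-6-(2-methylbut-3-en-2-yl)-3,5-bis(trimethylsilyloxy)cyclohexa-2,4-dien-1-one F2.
- F2 enolises to 1-[4-hydroxy-3-(2-methylbut-3-en-2-yl)-2,6-bis(trimethylsilyloxy)phenyl]ethanone F3.
- F3 is silylated at once by the excess reagent to 1-[3-(2-methylbut-3-en-2-yl)-2,4,6-tris(trimethylsilyloxy)phenyl]ethanone F4, which has no free ortho-OH and so cannot rearrange further or cyclise.
- Catalytic K2CO3 in MeOH at 0 °C then removes the silyl groups and gives 5.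

Step 3 (site-selective bis-MOM protection). The selectivity rests on steric and chelation differences between the 2-OH and the 6-OH; if the wrong chelated hydroxyl is capped, the isomer leading to the 6-substituted flavonol results. The fallback sets out from 3 and comes back at 6; it fixes the protection pattern before the allyl group is introduced and relies on chelation-directed Claisen regiochemistry instead.
- Compound 3 is mono-protected (MOMCl 1.1 equiv, i-Pr2NEt, CH2Cl2, 0 °C) to 1-[2-hydroxy-6-(methoxymethoxy)-4-(3-methylbut-2-enyloxy)phenyl]ethanone F5. The two chelated hydroxyls are equivalent, and the survivor is deactivated by its hydrogen bond.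
- Heating F5 in N,N-diethylaniline at 185 °C gives 4-acetyl-5-hydroxy-3-(methoxymethoxy)-6-(2-methylbut-3-en-2-yl)cyclohexa-2,4-dien-1-one F6. Bond fixation by the acetyl/2-OH chelate directs the shift to C3, between the chelated OH and the ether oxygen, as with resacetophenone 4-allyl ethers.
- F6 enolises to 1-[2,4-dihydroxy-6-(methoxymethoxy)-3-(2-methylbut-3-en-2-yl)phenyl]ethanone F7.
- The non-chelated, more acidic 4-OH of F7 is then capped (MOMCl 1.1 equiv, K2CO3, acetone, rt) to give 6.

Step 6 (Algar–Flynn–Oyamada reaction). Chalcones with a 6'-alkoxy group can divert to aurones. The fallback sets out from 10 and comes back at 12; it builds ring C first and adds the 3-OH afterwards.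
- Compound 10 is cyclised by oxa-Michael addition (NaOAc, EtOH, reflux) to racemic 5,7-bis(methoxymethoxy)-2-[4-(methoxymethoxy)phenyl]-8-(2-methylbut-3-en-2-yl)chroman-4-one F8.
- DDQ in refluxing dioxane dehydrogenates F8 to 5,7-bis(methoxymethoxy)-2-[4-(methoxymethoxy)phenyl]-8-(2-methylbut-3-en-2-yl)-4H-chromen-4-one F9.
- LiN(i-Pr)2 in THF at −78 °C deprotonates C3 to give 3-lithio-5,7-bis(methoxymethoxy)-2-[4-(methoxymethoxy)phenyl]-8-(2-methylbut-3-en-2-yl)-4H-chromen-4-one F10.
- B(OMe)3 traps F10 as lithium trimethoxy[5,7-bis(methoxymethoxy)-2-[4-(methoxymethoxy)phenyl]-8-(2-methylbut-3-en-2-yl)-4-oxo-4H-chromen-3-yl]borate F11.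
- Oxidation of the C–B bond with H2O2/NaOH at 0 °C gives 12 without touching the vinyl group.

Further compounds
F1 | step 2 | 1-[4-(3-methylbut-2-enyloxy)-2,6-bis(trimethylsilyloxy)phenyl]ethanone | CC(=O)c1c(O[Si](C)(C)C)cc(OCC=C(C)C)cc1O[Si](C)(C)C
F2 | step 2 | 4-acetyl-6-(2-methylbut-3-en-2-yl)-3,5-bis(trimethylsilyloxy)cyclohexa-2,4-dien-1-one (racemic) | CC(=O)C1=C(O[Si](C)(C)C)C(C(C)(C)C=C)C(=O)C=C1O[Si](C)(C)C
F3 | step 2 | 1-[4-hydroxy-3-(2-methylbut-3-en-2-yl)-2,6-bis(trimethylsilyloxy)phenyl]ethanone | CC(=O)c1c(O[Si](C)(C)C)cc(O)c(C(C)(C)C=C)c1O[Si](C)(C)C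
F4 | step 2 | 1-[3-(2-methylbut-3-en-2-yl)-2,4,6-tris(trimethylsilyloxy)phenyl]ethanone | CC(=O)c1c(O[Si](C)(C)C)cc(O[Si](C)(C)C)c(C(C)(C)C=C)c1O[Si](C)(C)C
F5 | step 3 | 1-[2-hydroxy-6-(methoxymethoxy)-4-(3-methylbut-2-enyloxy)phenyl]ethanone | CC(=O)c1c(O)cc(OCC=C(C)C)cc1OCOC
F6 | step 3 | 4-acetyl-5-hydroxy-3-(methoxymethoxy)-6-(2-methylbut-3-en-2-yl)cyclohexa-2,4-dien-1-one (racemic) | CC(=O)C1=C(O)C(C(C)(C)C=C)C(=O)C=C1OCOC
F7 | step 3 | 1-[2,4-dihydroxy-6-(methoxymethoxy)-3-(2-methylbut-3-en-2-yl)phenyl]ethanone | CC(=O)c1c(OCOC)cc(O)c(C(C)(C)C=C)c1O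
F8 | step 6 | 5,7-bis(methoxymethoxy)-2-[4-(methoxymethoxy)phenyl]-8-(2-methylbut-3-en-2-yl)chroman-4-one (racemic) | C=CC(C)(C)c1c(OCOC)cc(OCOC)c2c1OC(c1ccc(OCOC)cc1)CC2=O
F9 | step 6 | 5,7-bis(methoxymethoxy)-2-[4-(methoxymethoxy)phenyl]-8-(2-methylbut-3-en-2-yl)-4H-chromen-4-one | C=CC(C)(C)c1c(OCOC)cc(OCOC)c2c(=O)cc(-c3ccc(OCOC)cc3)oc12
F10 | step 6 | 3-lithio-5,7-bis(methoxymethoxy)-2-[4-(methoxymethoxy)phenyl]-8-(2-methylbut-3-en-2-yl)-4H-chromen-4-one | C=CC(C)(C)c1c(OCOC)cc(OCOC)c2c(=O)c([Li])c(-c3ccc(OCOC)cc3)oc12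
F11 | step 6 | lithium trimethoxy[5,7-bis(methoxymethoxy)-2-[4-(methoxymethoxy)phenyl]-8-(2-methylbut-3-en-2-yl)-4-oxo-4H-chromen-3-yl]borate | C=CC(C)(C)c1c(OCOC)cc(OCOC)c2c(=O)c([B-](OC)(OC)OC)c(-c3ccc(OCOC)cc3)oc12.[Li+]
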